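The six-membered carbocycle C1–C6 of the target, with hydroxymethyl carbon C7 on the tertiary carbinol C6 and an oxygen on neighbouring C1, is the carbon skeleton of benzoic acid oxygenated at its ipso and ortho carbons. Everything therefore rests on a microbial ipso,ortho cis-dihydroxylation of benzoic acid: in one whole-cell operation the arene is dearomatised, the C6–O and C1–O bonds are made, C6 receives its final absolute configuration and the C2=C3–C4=C5 diene is left for later oxygenation. The precursor is commercial benzoic acid itself, fed as its salt. Downstream, C7 is reduced, a C6-hydroxyl-directed epoxide at C4–C5 is opened by benzoate, and C1 is inverted with benzoate.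

Key step: step 1

Remarks on the chemistry:
- Ring atoms carry the target numbering throughout: C1 and C4 bear the benzoates, C5 the secondary hydroxyl, C6 the tertiary hydroxyl and C7. "Upper face" is the face of the C6 hydroxyl.
- Names of 8–12 and of the F compounds use these locants; CIP descriptors refer to each compound itself.
- Assumption: the dehydrogenase-deficient strain for step 1 is obtained from a culture collection, and its cells regenerate the NADH for the dioxygenase from fructose.
- Dienes 2–6 should be kept cold and free of acid, and used promptly.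

Step 1
Reactants: 1 benzoic acid (fed as its sodium salt)
Product: 2 (1S,2R)-1,2-dihydroxycyclohexa-3,5-diene-1-carboxylic acid
Conditions: Ralstonia eutropha B9 whole cells (benzoate 1,2-dioxygenase; mutant lacking the cis-diol dehydrogenase), air, fructose, phosphate buffer pH 7, 30 °C; then pH 3, EtOAc extraction
Reagents that add atoms: dioxygen, O=O
Why: Benzoate 1,2-dioxygenase, a Rieske non-haem iron enzyme, passes two electrons from NADH through its [2Fe–2S] cluster to a mononuclear divalent iron site, where bound O2 is activated and both oxygen atoms are delivered to one face of the ring at the carboxyl-bearing carbon and its neighbour. The reaction type is the established microbial arene cis-dihydroxylation, here on the native substrate of the enzyme. No ring is closed; only the C6–O and C1–O bonds form and the C2=C3–C4=C5 diene remains. Both new stereocentres (C6 and C1) are fixed by the active site, which anchors the carboxylate and exposes a single ipso/ortho edge, so the cis-diol should arise as the (1S,2R) enantiomer with C6 already as the target needs it. The step needs ipso,ortho regioselectivity and a stop at the diol stage: the first is inherent to this dioxygenase, the second is secured by the missing dehydrogenase, so the diol accumulates and is not rearomatised.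

Step 2
Reactants: 2 (1S,2R)-1,2-dihydroxycyclohexa-3,5-diene-1-carboxylic acid
Product: 3 methyl (1S,2R)-1,2-dihydroxycyclohexa-3,5-diene-1-carboxylate
Conditions: MeI, KHCO3, DMF, rt
Reagents that add atoms: iodomethane, CI
Why: Carboxylate O-alkylation (SN2 esterification) under weakly basic conditions should leave both hydroxyls untouched and avoids the acid that would dehydrate the dienediol.

Step 3
Reactants: 3 methyl (1S,2R)-1,2-dihydroxycyclohexa-3,5-diene-1-carboxylate
Product: 4 methyl (1S,2R)-1-hydroxy-2-[(triethylsilyl)oxy]cyclohexa-3,5-diene-1-carboxylate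
Conditions: TESCl, imidazole, DMF, 0 °C
Reagents that add atoms: chlorotriethylsilane, CC[Si](Cl)(CC)CC
Why: Selective O-silylation should take the secondary C1 hydroxyl because the tertiary C6 hydroxyl beside the ester is too hindered for TESCl at 0 °C, and the capped C1 oxygen can no longer direct an oxidant to C2=C3.

Step 4
Reactants: 4 methyl (1S,2R)-1-hydroxy-2-[(triethylsilyl)oxy]cyclohexa-3,5-diene-1-carboxylate
Product: 5 (1R,6R)-1-(hydroxymethyl)-6-[(triethylsilyl)oxy]cyclohexa-2,4-dien-1-ol
Conditions: iBu2AlH (4 equiv), CH2Cl2, −78 to 0 °C; aq. potassium sodium tartrate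
Reagents that add atoms: none
Why: Hydride reduction of the ester to the primary alcohol (C7) is assisted by the aluminium alkoxide of the neighbouring C6 hydroxyl, and at low temperature the silyl ether should neither cleave nor migrate; the geometry at C6 is unchanged and only its descriptor switches.

Step 5
Reactants: 5 (1R,6R)-1-(hydroxymethyl)-6-[(triethylsilyl)oxy]cyclohexa-2,4-dien-1-ol
Product: 6 (1R,6R)-1-{[(tert-butyldiphenylsilyl)oxy]methyl}-6-[(triethylsilyl)oxy]cyclohexa-2,4-dien-1-ol
Conditions: TBDPSCl, imidazole, CH2Cl2, 0 °C to rt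
Reagents that add atoms: tert-butyl(chloro)diphenylsilane, CC(C)(C)[Si](Cl)(c1ccccc1)c1ccccc1
Why: Selective O-silylation of the primary C7 hydroxyl over the tertiary C6 hydroxyl gives an acid-stable ether that should outlast the later removal of the triethylsilyl group.

Step 6
Reactants: 6 (1R,6R)-1-{[(tert-butyldiphenylsilyl)oxy]methyl}-6-[(triethylsilyl)oxy]cyclohexa-2,4-dien-1-ol, 7 tert-butyl hydroperoxide
Product: 8 (1R,4S,5S,6S)-6-{[(tert-butyldiphenylsilyl)oxy]methyl}-4,5-epoxy-1-[(triethylsilyl)oxy]cyclohex-2-en-6-ol (epoxide oxygen on the upper face)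
Conditions: VO(acac)2 (5 mol %), t-BuOOH (anhydrous, decane), CH2Cl2, 0 °C to rt
Reagents that add atoms: none
Why: In this hydroxyl-directed vanadium-catalysed epoxidation the C6 alkoxide binds the vanadium alkyl peroxide and should deliver oxygen to the allylic C4=C5 bond on its own face, which sets C4 and C5, while C2=C3 is only homoallylic to the directing group and is shielded on that face by the C1 silyl ether.

Step 7
Reactants: 8 (1R,4S,5S,6S)-6-{[(tert-butyldiphenylsilyl)oxy]methyl}-4,5-epoxy-1-[(triethylsilyl)oxy]cyclohex-2-en-6-ol, 1 benzoic acid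
Product: 9 (1R,4R,5S,6S)-4-(benzoyloxy)-6-{[(tert-butyldiphenylsilyl)oxy]methyl}-1-[(triethylsilyl)oxy]cyclohex-2-ene-5,6-diol
Conditions: PhCO2H, Ti(OiPr)4, CH2Cl2, 0 °C to rt
Reagents that add atoms: none
Why: Titanium-mediated opening of a 2,3-epoxy alcohol by a carboxylic acid occurs at the carbon remote from the hydroxyl, here C4, which is also the allylic and less hindered epoxide carbon, and the SN2 attack inverts C4 so that the benzoate should end trans to the C5 hydroxyl, which stays cis to the C6 hydroxyl.

Step 8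
Reactants: 9 (1R,4R,5S,6S)-4-(benzoyloxy)-6-{[(tert-butyldiphenylsilyl)oxy]methyl}-1-[(triethylsilyl)oxy]cyclohex-2-ene-5,6-diol
Product: 10 (1R,4R,5S,6R)-4-(benzoyloxy)-6-{[(tert-butyldiphenylsilyl)oxy]methyl}cyclohex-2-ene-1,5,6-triol
Conditions: PPTS (cat.), MeOH/CH2Cl2, 0 °C
Reagents that add atoms: none
Why: Acid-catalysed methanolysis (selective desilylation) should cleave the triethylsilyl ether far faster than the primary TBDPS ether, and the non-basic medium avoids benzoyl migration from O4 to O5.

Step 9
Reactants: 10 (1R,4R,5S,6R)-4-(benzoyloxy)-6-{[(tert-butyldiphenylsilyl)oxy]methyl}cyclohex-2-ene-1,5,6-triol, 1 benzoic acid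
Product: 11 (1S,4R,5S,6S)-6-{[(tert-butyldiphenylsilyl)oxy]methyl}-5,6-dihydroxycyclohex-2-ene-1,4-diyl dibenzoate
Conditions: PhCO2H, PPh3, DIAD, THF, 0 °C to rt
Reagents that add atoms: none
Why: In this Mitsunobu reaction only the allylic secondary C1 hydroxyl should be displaced (C6–OH is tertiary, C5–OH is flanked by the quaternary C6 and the acyloxy-bearing C4), and SN2 attack by benzoate inverts C1 so that its ester ends trans to the C6 hydroxyl.

Step 10
Reactants: 11 (1S,4R,5S,6S)-6-{[(tert-butyldiphenylsilyl)oxy]methyl}-5,6-dihydroxycyclohex-2-ene-1,4-diyl dibenzoate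
Product: 12 (1S,4R,5S,6S)-5,6-dihydroxy-6-(hydroxymethyl)cyclohex-2-ene-1,4-diyl dibenzoate (CNP0212417.1)
Conditions: HF·pyridine, pyridine, THF, 0 °C to rt
Reagents that add atoms: none
Why: Fluoride-mediated desilylation under acidic, non-basic conditions should free O7 without benzoyl migration from O1 to O7 or from O4 to O5 and without touching the allylic esters or any stereocentre.

Compound list
1 | benzoic acid | OC(=O)c1ccccc1 | starting material
2 | (1S,2R)-1,2-dihydroxycyclohexa-3,5-diene-1-carboxylic acid | O[C@@H]1C=CC=C[C@@]1(O)C(=O)O | intermediate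
3 | methyl (1S,2R)-1,2-dihydroxycyclohexa-3,5-diene-1-carboxylate | O[C@@H]1C=CC=C[C@@]1(O)C(=O)OC | intermediate
4 | methyl (1S,2R)-1-hydroxy-2-[(triethylsilyl)oxy]cyclohexa-3,5-diene-1-carboxylate | CC[Si](CC)(CC)O[C@@H]1C=CC=C[C@@]1(O)C(=O)OC | intermediate
5 | (1R,6R)-1-(hydroxymethyl)-6-[(triethylsilyl)oxy]cyclohexa-2,4-dien-1-ol | CC[Si](CC)(CC)O[C@@H]1C=CC=C[C@@]1(O)CO | intermediate
6 | (1R,6R)-1-{[(tert-butyldiphenylsilyl)oxy]methyl}-6-[(triethylsilyl)oxy]cyclohexa-2,4-dien-1-ol | CC[Si](CC)(CC)O[C@@H]1C=CC=C[C@@]1(O)CO[Si](c2ccccc2)(c2ccccc2)C(C)(C)C | intermediate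
7 | tert-butyl hydroperoxide | CC(C)(C)OO | starting material
8 | (1R,4S,5S,6S)-6-{[(tert-butyldiphenylsilyl)oxy]methyl}-4,5-epoxy-1-[(triethylsilyl)oxy]cyclohex-2-en-6-ol; systematic: (1S,2S,3R,6S)-2-{[(tert-butyldiphenylsilyl)oxy]methyl}-3-[(triethylsilyl)oxy]-7-oxabicyclo[4.1.0]hept-4-en-2-ol | CC[Si](CC)(CC)O[C@@H]1C=C[C@@H]2O[C@@H]2[C@@]1(O)CO[Si](c3ccccc3)(c3ccccc3)C(C)(C)C | intermediate
9 | (1R,4R,5S,6S)-4-(benzoyloxy)-6-{[(tert-butyldiphenylsilyl)oxy]methyl}-1-[(triethylsilyl)oxy]cyclohex-2-ene-5,6-diol | CC[Si](CC)(CC)O[C@@H]1C=C[C@@H](OC(=O)c2ccccc2)[C@H](O)[C@@]1(O)CO[Si](c2ccccc2)(c2ccccc2)C(C)(C)C | intermediate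
10 | (1R,4R,5S,6R)-4-(benzoyloxy)-6-{[(tert-butyldiphenylsilyl)oxy]methyl}cyclohex-2-ene-1,5,6-triol | O[C@@H]1C=C[C@@H](OC(=O)c2ccccc2)[C@H](O)[C@@]1(O)CO[Si](c2ccccc2)(c2ccccc2)C(C)(C)C | intermediate
11 | (1S,4R,5S,6S)-6-{[(tert-butyldiphenylsilyl)oxy]methyl}-5,6-dihydroxycyclohex-2-ene-1,4-diyl dibenzoate | O=C(O[C@H]1C=C[C@@H](OC(=O)c2ccccc2)[C@H](O)[C@@]1(O)CO[Si](c2ccccc2)(c2ccccc2)C(C)(C)C)c1ccccc1 | intermediate
12 | (1S,4R,5S,6S)-5,6-dihydroxy-6-(hydroxymethyl)cyclohex-2-ene-1,4-diyl dibenzoate | O=C(O[C@H]1C=C[C@@H](OC(=O)c2ccccc2)[C@H](O)[C@@]1(O)CO)c1ccccc1 | target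

Total step count: 10. Longest linear sequence: 10 steps (1 to 12).

Steps most likely to fail

1. Step 9 (Mitsunobu inversion at C1). The backside displacement at the hindered allylic C1 may be slow, so that allylic transposition to C3 or elimination competes, or the C5 hydroxyl may be activated as well. The fallback replaces substitution by oxidation, directed reduction and acylation. It sets out from triol 10: MnO2 in CH2Cl2 at rt should oxidise only the allylic C1 alcohol to the enone (4R,5S,6S)-4-(benzoyloxy)-6-{[(tert-butyldiphenylsilyl)oxy]methyl}-5,6-dihydroxycyclohex-2-en-1-one F3. Reduction with Me4NBH(OAc)3 in MeCN/AcOH at −20 °C, in which boron bound to the C6 and C5 hydroxyls delivers hydride to the upper face of the carbonyl, should give the C1-epimeric triol (1S,4R,5S,6R)-4-(benzoyloxy)-6-{[(tert-butyldiphenylsilyl)oxy]methyl}cyclohex-2-ene-1,5,6-triol F4, with the C1 hydroxyl trans to the C6 hydroxyl. Benzoylation of this allylic hydroxyl with BzCl (1 equiv) and pyridine in CH2Cl2 at −40 °C comes back to the route at 11.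

2. Step 6 (directed epoxidation). Site selectivity between C4=C5 and C2=C3 may be lost, or the allylic epoxide may rearrange on the Lewis-acidic vanadium. The fallback builds the epoxide through a tether instead of by oxygen transfer. It sets out from 6: deprotonation of the C6 hydroxyl with n-BuLi in THF at −78 °C, capture with CO2 and addition of I2 should close the cis-fused five-membered iodocarbonate (1R,4R,5R,6S)-6-{[(tert-butyldiphenylsilyl)oxy]methyl}-4-iodo-1-[(triethylsilyl)oxy]cyclohex-2-ene-5,6-diyl carbonate F1, with oxygen on C5 on the upper face and iodine on C4 on the lower face. K2CO3 in MeOH at 0 °C should then cleave the carbonate, and the C5 alkoxide displaces the trans iodide, which comes back to the route at 8.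

3. Step 7 (epoxide opening by benzoate). Isopropoxide may be transferred from titanium in place of benzoate, or the Lewis acid may rearrange the allylic epoxide before it is opened. The fallback separates C–O bond formation from acylation. It sets out from 8: hydrolysis in THF/aqueous NaOAc–AcOH buffer (pH about 5) at rt should open the epoxide at allylic C4 with inversion to (1R,4R,5S,6S)-6-{[(tert-butyldiphenylsilyl)oxy]methyl}-1-[(triethylsilyl)oxy]cyclohex-2-ene-4,5,6-triol F2. BzCl (1 equiv) and 2,4,6-collidine in CH2Cl2 at −40 °C should then acylate the allylic C4 hydroxyl in preference to the C5 hydroxyl beside the quaternary C6 and to the tertiary C6 hydroxyl, which comes back to the route at 9.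

Further compounds
F1 | step 6 | (1R,4R,5R,6S)-6-{[(tert-butyldiphenylsilyl)oxy]methyl}-4-iodo-1-[(triethylsilyl)oxy]cyclohex-2-ene-5,6-diyl carbonate (cyclic) | CC[Si](CC)(CC)O[C@@H]1C=C[C@@H](I)[C@@H]2OC(=O)O[C@]12CO[Si](c3ccccc3)(c3ccccc3)C(C)(C)C
F2 | step 7 | (1R,4R,5S,6S)-6-{[(tert-butyldiphenylsilyl)oxy]methyl}-1-[(triethylsilyl)oxy]cyclohex-2-ene-4,5,6-triol | CC[Si](CC)(CC)O[C@@H]1C=C[C@@H](O)[C@H](O)[C@@]1(O)CO[Si](c2ccccc2)(c2ccccc2)C(C)(C)C
F3 | step 9 | (4R,5S,6S)-4-(benzoyloxy)-6-{[(tert-butyldiphenylsilyl)oxy]methyl}-5,6-dihydroxycyclohex-2-en-1-one | O=C1C=C[C@@H](OC(=O)c2ccccc2)[C@H](O)[C@@]1(O)CO[Si](c2ccccc2)(c2ccccc2)C(C)(C)C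
F4 | step 9 | (1S,4R,5S,6R)-4-(benzoyloxy)-6-{[(tert-butyldiphenylsilyl)oxy]methyl}cyclohex-2-ene-1,5,6-triol | O[C@H]1C=C[C@@H](OC(=O)c2ccccc2)[C@H](O)[C@@]1(O)CO[Si](c2ccccc2)(c2ccccc2)C(C)(C)C
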